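Retrosynthesis: the six phenols are masked as benzyl ethers and H2 is removed across C3–C4. The C3=C4 bond of ring C is then cut by metathesis, followed by the C3–O(acyl), O1–C2 and C2–C3 bonds.
Enabling feature: C3 of ring C carries the ester oxygen, and its neighbour C4 is a bare methylene bonded to C4a of ring A. One oxidation level higher, ring C is therefore a 3-acyloxy-2H-chromene, a cyclic enol ester whose C3=C4 bond divides into a ring A styrene and a 1-acyloxyvinyl group on C2.
Forward: rings A, B and D are bought as arenes. Ethyne is added to the ring B aldehyde (C2–C3), ring A is attached through O1, the ring D acid is added across the alkyne (C3–O), and ring C is closed last.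
Stereochemistry: C2 comes from a lipase resolution of the propargylic alcohol and is inverted once in the Mitsunobu etherification. C3 comes from syn hydrogenation of C3=C4 on the face away from ring B, which gives the 2,3-cis (2R,3R) ester.
Key step: step 10

Assumption: 3,4-bis(benzyloxy)benzaldehyde, the dibenzyl ether of 3,4-dihydroxybenzaldehyde, is taken as a purchasable material, and the lipase is taken to acylate the R alcohol faster, as the size rule for secondary alcohols predicts (ethynyl small, aryl large).

Step 1
Reactants: 1 3,4-bis(benzyloxy)benzaldehyde; 2 ethynylmagnesium bromide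
Product: 3 rac-1-[3,4-bis(benzyloxy)phenyl]prop-2-yn-1-ol
Conditions: HC≡CMgBr (1.3 equiv, 0.5 M in THF), THF, 0 °C to rt; aq NH4Cl
Reagents that add atoms: none
Why: Grignard 1,2-addition of the alkynyl nucleophile to a non-enolisable aromatic aldehyde forms the C2–C3 bond, and the new carbinol centre (the future C2) is formed racemic here and resolved in step 2.

Step 2
Reactants: 3 rac-1-[3,4-bis(benzyloxy)phenyl]prop-2-yn-1-ol
Product: 4 (R)-1-[3,4-bis(benzyloxy)phenyl]prop-2-yn-1-yl acetate
Conditions: Novozym 435 (immobilised Candida antarctica lipase B), vinyl acetate (3 equiv), MTBE–toluene, 35 °C, stopped a little short of half conversion; chromatography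
Reagents that add atoms: vinyl acetate, C=COC(C)=O
Why: Lipase-catalysed kinetic resolution by irreversible transesterification, established for terminal 1-arylprop-2-yn-1-ols: the enzyme acylates the enantiomer whose slim ethynyl group fits its small pocket and whose aryl group points into the large one, which is the R alcohol, so that the C2 stereocentre enters the route as the R acetate and stopping short of half conversion protects its purity.

Step 3
Reactants: 4 (R)-1-[3,4-bis(benzyloxy)phenyl]prop-2-yn-1-yl acetate
Product: 5 (R)-1-[3,4-bis(benzyloxy)phenyl]prop-2-yn-1-ol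
Conditions: K2CO3 (0.2 equiv), MeOH–THF, 0 °C to rt
Reagents that add atoms: none
Why: Base-catalysed transesterification with methanol breaks the acyl–oxygen bond only, so the C–O bond at the stereocentre is untouched and the R configuration is retained.

Step 4
Reactants: 6 2,4,6-trihydroxybenzaldehyde
Product: 7 4,6-bis(benzyloxy)-2-hydroxybenzaldehyde
Conditions: BnBr (2.0 equiv), K2CO3 (2.0 equiv), DMF, 0 °C to rt
Reagents that add atoms: benzyl bromide, BrCc1ccccc1
Why: Williamson etherification under stoichiometric control: the 4-OH and one of the two equivalent ortho OH groups are alkylated, whereas the last ortho OH is tied up in a hydrogen bond to the formyl oxygen, is the least nucleophilic and stays free.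

Step 5
Reactants: 7 4,6-bis(benzyloxy)-2-hydroxybenzaldehyde
Product: 8 3,5-bis(benzyloxy)-2-vinylphenol
Conditions: MePPh3Br (2.5 equiv), KOt-Bu (2.5 equiv), THF, 0 °C to rt; aq NH4Cl; used at once
Reagents that add atoms: methyltriphenylphosphonium bromide, C[P+](c1ccccc1)(c1ccccc1)c1ccccc1.[Br-]
Why: Wittig methylenation with excess ylide, the first equivalent of base being taken up by the phenol, is the standard conversion of salicylaldehydes into 2-vinylphenols and touches neither benzyl ether.

Step 6
Reactants: 5 (R)-1-[3,4-bis(benzyloxy)phenyl]prop-2-yn-1-ol; 8 3,5-bis(benzyloxy)-2-vinylphenol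
Product: 9 1,5-bis(benzyloxy)-3-{[(1S)-1-[3,4-bis(benzyloxy)phenyl]prop-2-yn-1-yl]oxy}-2-vinylbenzene
Conditions: PPh3 (1.3 equiv), DIAD (1.3 equiv), toluene, −20 °C to 0 °C
Reagents that add atoms: none
Why: Mitsunobu etherification: the phenoxide displaces the alkoxyphosphonium group of 5 in an SN2 manner, so the R carbinol centre is inverted to the S ether, which has the spatial arrangement of C2 in the target, while the non-polar solvent, the low temperature and the inductively withdrawing ethynyl group hold back ionisation of the electron-rich benzylic centre.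

Step 7
Reactants: 10 3,5-dihydroxy-4-methoxybenzoic acid
Product: 11 benzyl 3,5-bis(benzyloxy)-4-methoxybenzoate
Conditions: BnBr (3.3 equiv), K2CO3 (3.5 equiv), DMF, 60 °C
Reagents that add atoms: benzyl bromide, BrCc1ccccc1
Why: Williamson etherification of both phenols with concurrent O-alkylation of the carboxylate is an exhaustive benzylation that needs no selectivity.

Step 8
Reactants: 11 benzyl 3,5-bis(benzyloxy)-4-methoxybenzoate
Product: 12 3,5-bis(benzyloxy)-4-methoxybenzoic acid
Conditions: KOH, THF–MeOH–H2O, 50 °C; then aq HCl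
Reagents that add atoms: potassium hydroxide, [K+].[OH-]
Why: Saponification (acyl–oxygen cleavage by hydroxide) removes only the benzyl ester, since the aryl benzyl and aryl methyl ethers are inert to aqueous base.

Step 9
Reactants: 9 1,5-bis(benzyloxy)-3-{[(1S)-1-[3,4-bis(benzyloxy)phenyl]prop-2-yn-1-yl]oxy}-2-vinylbenzene; 12 3,5-bis(benzyloxy)-4-methoxybenzoic acid
Product: 13 (3R)-3-[3,4-bis(benzyloxy)phenyl]-3-[3,5-bis(benzyloxy)-2-vinylphenoxy]prop-1-en-2-yl 3,5-bis(benzyloxy)-4-methoxybenzoate (same spatial arrangement as 9; the descriptor changes only because the priorities change)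
Conditions: [RuCl2(p-cymene)]2 (2.5 mol %), P(2-furyl)3 (5 mol %), Na2CO3 (10 mol %), toluene, 50 °C
Reagents that add atoms: none
Why: Ruthenium-catalysed Markovnikov addition of a carboxylic acid to a terminal alkyne: the carboxylate attacks the internal carbon of the metal-bound alkyne and protodemetalation gives the 1-acyloxyvinyl group, the electron-poor phosphine with catalytic carbonate being the catalyst variant that favours this regiochemistry over the vinylidene (anti-Markovnikov) path, and neither the styrene nor the C2 centre takes part.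

Step 10
Reactants: 13 (3R)-3-[3,4-bis(benzyloxy)phenyl]-3-[3,5-bis(benzyloxy)-2-vinylphenoxy]prop-1-en-2-yl 3,5-bis(benzyloxy)-4-methoxybenzoate
Product: 14 (2R)-5,7-bis(benzyloxy)-2-[3,4-bis(benzyloxy)phenyl]-2H-chromen-3-yl 3,5-bis(benzyloxy)-4-methoxybenzoate
Conditions: RuCl2(=CHPh)(PCy3)(SIMes) (second-generation Grubbs catalyst, 10 mol % in two portions), 1,4-benzoquinone (20 mol %), toluene (2 mM), 50 °C, argon sparge, dark
Reagents that add atoms: none
Why: Ring-closing olefin metathesis by the metallacyclobutane mechanism: after loss of PCy3 the ruthenium carbene exchanges with the monosubstituted ring A styrene to give the C4 benzylidene, which adds across the 1-acyloxyvinyl group with C4 bonding to C3 and ruthenium to the terminal CH2, and cycloreversion forms C3=C4 and hands on Ru=CH2, which leaves as ethene. The closest known reactions are the ring-closing metathesis of 2-vinylphenyl allyl ethers to 2H-chromenes and of acyclic enol esters, enol ethers and silyl enol ethers to their cyclic counterparts with the same class of catalyst. Ring C closes as a six-membered ring (O1, C2, C3, C4, C4a, C8a) in which the cis-fixed C4a–C8a arene bond and the O1–C2 ether hold the two alkenes close, so closure should outrun cross metathesis at high dilution. No stereocentre is formed; C2, set in step 6, has no metathesis-active bond and is only a spectator. The step needs site selectivity (carbene loading at the styrene, closure at the substituted carbon of the enol ester), which is secured because the acyloxy-bearing carbon is fully substituted, so an acyloxycarbene of ruthenium is disfavoured and only the CH2 end is released. It also needs C2 to stay intact, which is secured by 1,4-benzoquinone (it intercepts ruthenium hydrides that would move the alkene toward C2) and by working at 50 °C in the dark (which holds back 6π ring opening of the 2H-chromene).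

Step 11
Reactants: 14 (2R)-5,7-bis(benzyloxy)-2-[3,4-bis(benzyloxy)phenyl]-2H-chromen-3-yl 3,5-bis(benzyloxy)-4-methoxybenzoate
Product: 15 (2R,3R)-5,7-bis(benzyloxy)-2-[3,4-bis(benzyloxy)phenyl]chroman-3-yl 3,5-bis(benzyloxy)-4-methoxybenzoate (2,3-cis)
Conditions: H2 (3 bar), 5% Rh/Al2O3, EtOAc, rt, dark; stopped after uptake of one equivalent of H2
Reagents that add atoms: none
Why: Heterogeneous syn hydrogenation of a trisubstituted enol ester: allylic strain between the C3 acyloxy group and the C2 aryl group pushes ring B into a pseudoaxial position, so the alkene meets the metal surface through the opposite face and the new H-3 ends up cis to H-2, which sets C3 as R with the ester cis to ring B, and rhodium on alumina is chosen because it saturates alkenes with little hydrogenolysis of benzyl ethers or of the allylic, benzylic O1–C2 bond.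

Step 12
Reactants: 15 (2R,3R)-5,7-bis(benzyloxy)-2-[3,4-bis(benzyloxy)phenyl]chroman-3-yl 3,5-bis(benzyloxy)-4-methoxybenzoate
Product: 16 (−)-epicatechin 3-O-(4-O-methylgallate), (2R,3R)-2-(3,4-dihydroxyphenyl)-5,7-dihydroxychroman-3-yl 3,5-dihydroxy-4-methoxybenzoate
Conditions: H2 (1 atm), 20% Pd(OH)2/C, THF–MeOH, rt; filtered under argon
Reagents that add atoms: none
Why: Catalytic hydrogenolysis of aryl benzyl ethers, the standard last step for benzylated flavan-3-ol gallates: the six primary benzylic C–O bonds are cleaved much faster than the hindered secondary O1–C2 bond of the now saturated ring C, and the neutral conditions leave the ester, the methyl ether and both stereocentres untouched.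

Compound list
1 | 3,4-bis(benzyloxy)benzaldehyde | O=Cc1ccc(OCc2ccccc2)c(OCc2ccccc2)c1 | starting material
2 | ethynylmagnesium bromide | C#C[Mg]Br | starting material
3 | rac-1-[3,4-bis(benzyloxy)phenyl]prop-2-yn-1-ol | OC(C#C)c1ccc(OCc2ccccc2)c(OCc2ccccc2)c1 | intermediate
4 | (R)-1-[3,4-bis(benzyloxy)phenyl]prop-2-yn-1-yl acetate | CC(=O)O[C@H](C#C)c1ccc(OCc2ccccc2)c(OCc2ccccc2)c1 | intermediate
5 | (R)-1-[3,4-bis(benzyloxy)phenyl]prop-2-yn-1-ol | O[C@H](C#C)c1ccc(OCc2ccccc2)c(OCc2ccccc2)c1 | intermediate
6 | 2,4,6-trihydroxybenzaldehyde | O=Cc1c(O)cc(O)cc1O | starting material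
7 | 4,6-bis(benzyloxy)-2-hydroxybenzaldehyde | O=Cc1c(O)cc(OCc2ccccc2)cc1OCc1ccccc1 | intermediate
8 | 3,5-bis(benzyloxy)-2-vinylphenol | C=Cc1c(O)cc(OCc2ccccc2)cc1OCc1ccccc1 | intermediate
9 | 1,5-bis(benzyloxy)-3-{[(1S)-1-[3,4-bis(benzyloxy)phenyl]prop-2-yn-1-yl]oxy}-2-vinylbenzene | C=Cc1c(OCc2ccccc2)cc(OCc2ccccc2)cc1O[C@@H](C#C)c1ccc(OCc2ccccc2)c(OCc2ccccc2)c1 | intermediate
10 | 3,5-dihydroxy-4-methoxybenzoic acid | COc1c(O)cc(C(=O)O)cc1O | starting material
11 | benzyl 3,5-bis(benzyloxy)-4-methoxybenzoate | COc1c(OCc2ccccc2)cc(C(=O)OCc2ccccc2)cc1OCc1ccccc1 | intermediate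
12 | 3,5-bis(benzyloxy)-4-methoxybenzoic acid | COc1c(OCc2ccccc2)cc(C(=O)O)cc1OCc1ccccc1 | intermediate
13 | (3R)-3-[3,4-bis(benzyloxy)phenyl]-3-[3,5-bis(benzyloxy)-2-vinylphenoxy]prop-1-en-2-yl 3,5-bis(benzyloxy)-4-methoxybenzoate | C=Cc1c(OCc2ccccc2)cc(OCc2ccccc2)cc1O[C@@H](C(=C)OC(=O)c1cc(OCc2ccccc2)c(OC)c(OCc2ccccc2)c1)c1ccc(OCc2ccccc2)c(OCc2ccccc2)c1 | intermediate
14 | (2R)-5,7-bis(benzyloxy)-2-[3,4-bis(benzyloxy)phenyl]-2H-chromen-3-yl 3,5-bis(benzyloxy)-4-methoxybenzoate | COc1c(OCc2ccccc2)cc(C(=O)OC2=Cc3c(OCc4ccccc4)cc(OCc4ccccc4)cc3O[C@@H]2c2ccc(OCc3ccccc3)c(OCc3ccccc3)c2)cc1OCc1ccccc1 | intermediate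
15 | (2R,3R)-5,7-bis(benzyloxy)-2-[3,4-bis(benzyloxy)phenyl]chroman-3-yl 3,5-bis(benzyloxy)-4-methoxybenzoate | COc1c(OCc2ccccc2)cc(C(=O)O[C@@H]2Cc3c(OCc4ccccc4)cc(OCc4ccccc4)cc3O[C@@H]2c2ccc(OCc3ccccc3)c(OCc3ccccc3)c2)cc1OCc1ccccc1 | intermediate
16 | (−)-epicatechin 3-O-(4-O-methylgallate) | COc1c(O)cc(C(=O)O[C@@H]2Cc3c(O)cc(O)cc3O[C@@H]2c2ccc(O)c(O)c2)cc1O | target

Total step count: 12
Longest linear sequence: 8 steps (1, 2, 3, 6, 9, 10, 11, 12)

Steps most likely to fail

Step 10. Carbene loading at the 2,6-dioxygenated styrene may be slow, and an ortho ether oxygen may tie up the loaded carbene. The catalyst may then decay to ruthenium hydrides before it closes onto the hindered 1,1-disubstituted alkene. The fallback is a relay ring-closing metathesis that delivers the carbene to C4 intramolecularly. It sets out from 7. A Wittig reaction with the ylide from hex-5-en-1-yltriphenylphosphonium bromide and KN(SiMe3)2 (excess, THF) should give 3,5-bis(benzyloxy)-2-(hepta-1,6-dien-1-yl)phenol F1 as an E/Z mixture whose geometry is lost later. Mitsunobu etherification with 5 under the conditions of step 6 should give the S propargylic relay ether F2. Addition of 12 under the conditions of step 9 should give the relay enol ester F3. With RuCl2(=CHPh)(PCy3)(SIMes) the catalyst loads at the unhindered terminal alkene and expels cyclopentene. It thereby arrives as the ring A benzylidene, which closes onto the enol ester. The fallback comes back to the route at 14.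

Step 6. The alkoxyphosphonium salt of the electron-rich benzylic, propargylic alcohol may partly ionise, which erodes the configuration at C2. The electron-rich phenol may also be alkylated at carbon. The fallback is an enantioconvergent copper-catalysed propargylic etherification, which makes the resolution unnecessary. It sets out from 3. Ac2O and pyridine should give rac-1-[3,4-bis(benzyloxy)phenyl]prop-2-yn-1-yl acetate F4. With [Cu(MeCN)4]BF4, a chiral 2,6-bis(oxazolinyl)pyridine ligand and i-Pr2NEt in THF at low temperature, both enantiomers pass through the same catalyst-bound copper allenylidene. This is captured at the propargylic carbon by the phenol oxygen of 7, which is chosen over 8 because its formyl group lowers the nucleophilicity of the ring carbons. The ligand antipode is picked to deliver 2,4-bis(benzyloxy)-6-{[(1S)-1-[3,4-bis(benzyloxy)phenyl]prop-2-yn-1-yl]oxy}benzaldehyde F5. Wittig methylenation with one equivalent of Ph3P=CH2 (THF, −78 °C to 0 °C) comes back to the route at 9.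

Step 11. Facial selectivity may be poor, or hydrogenolysis of the vinylic C3–O bond or the allylic O1–C2 bond may outrun saturation of the alkene. The fallback sets C3 by hydride delivery to a ketone instead of by hydrogenation. It sets out from 14. MeLi (2 equiv, THF, −78 °C) cleaves the enol ester regiospecifically to lithium (2R)-5,7-bis(benzyloxy)-2-[3,4-bis(benzyloxy)phenyl]-2H-chromen-3-olate F6. Protonation with AcOH at −78 °C should then give (2R)-5,7-bis(benzyloxy)-2-[3,4-bis(benzyloxy)phenyl]chroman-3-one F7 without enolisation toward C2. LiBH(s-Bu)3 (THF, −78 °C) attacks the carbonyl group from the face away from ring B and should give 5,7,3',4'-tetra-O-benzyl-(−)-epicatechin F8. Steglich-type esterification with 12 (EDC·HCl, DMAP, CH2Cl2) comes back to the route at 15.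

Further compounds
F1 | step 10 | 3,5-bis(benzyloxy)-2-(hepta-1,6-dien-1-yl)phenol (E/Z mixture) | C=CCCCC=Cc1c(O)cc(OCc2ccccc2)cc1OCc1ccccc1
F2 | step 10 | 1,5-bis(benzyloxy)-3-{[(1S)-1-[3,4-bis(benzyloxy)phenyl]prop-2-yn-1-yl]oxy}-2-(hepta-1,6-dien-1-yl)benzene | C=CCCCC=Cc1c(OCc2ccccc2)cc(OCc2ccccc2)cc1O[C@@H](C#C)c1ccc(OCc2ccccc2)c(OCc2ccccc2)c1
F3 | step 10 | (3R)-3-[3,4-bis(benzyloxy)phenyl]-3-[3,5-bis(benzyloxy)-2-(hepta-1,6-dien-1-yl)phenoxy]prop-1-en-2-yl 3,5-bis(benzyloxy)-4-methoxybenzoate | C=CCCCC=Cc1c(OCc2ccccc2)cc(OCc2ccccc2)cc1O[C@@H](C(=C)OC(=O)c1cc(OCc2ccccc2)c(OC)c(OCc2ccccc2)c1)c1ccc(OCc2ccccc2)c(OCc2ccccc2)c1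
F4 | step 6 | rac-1-[3,4-bis(benzyloxy)phenyl]prop-2-yn-1-yl acetate | CC(=O)OC(C#C)c1ccc(OCc2ccccc2)c(OCc2ccccc2)c1
F5 | step 6 | 2,4-bis(benzyloxy)-6-{[(1S)-1-[3,4-bis(benzyloxy)phenyl]prop-2-yn-1-yl]oxy}benzaldehyde | O=Cc1c(OCc2ccccc2)cc(OCc2ccccc2)cc1O[C@@H](C#C)c1ccc(OCc2ccccc2)c(OCc2ccccc2)c1
F6 | step 11 | lithium (2R)-5,7-bis(benzyloxy)-2-[3,4-bis(benzyloxy)phenyl]-2H-chromen-3-olate | [Li+].[O-]C1=Cc2c(OCc3ccccc3)cc(OCc3ccccc3)cc2O[C@@H]1c1ccc(OCc2ccccc2)c(OCc2ccccc2)c1
F7 | step 11 | (2R)-5,7-bis(benzyloxy)-2-[3,4-bis(benzyloxy)phenyl]chroman-3-one | O=C1Cc2c(OCc3ccccc3)cc(OCc3ccccc3)cc2O[C@@H]1c1ccc(OCc2ccccc2)c(OCc2ccccc2)c1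
F8 | step 11 | 5,7,3',4'-tetra-O-benzyl-(−)-epicatechin, (2R,3R) | O[C@@H]1Cc2c(OCc3ccccc3)cc(OCc3ccccc3)cc2O[C@@H]1c1ccc(OCc2ccccc2)c(OCc2ccccc2)c1
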